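## Analysis of the target

Atom labels used throughout: C7 is the carbinol carbon bearing ring B, C8 the ring CH that carries C7, C9 the ring OCH2 next to C8; C7' is the benzylic CH2 bearing ring A, C8' the ring CH that carries C7', C9' the ring OCH2 next to C8'.

Target 16 is a 3,4-disubstituted tetrahydrofuran (ring atoms O, C9, C8, C8', C9'). C8' carries the C7' methylene attached to ring A, and C8 carries the secondary benzylic carbinol C7 attached to ring B; both rings are the same 3-hydroxy-4-methoxyphenyl unit. There are three contiguous stereocenters, C7 (S), C8 (S) and C8' (R): the two ring substituents are cis, and C7 must be set relative to C8 across a freely rotating exocyclic bond. The cis arrangement is the less stable one, so any intermediate with a carbonyl group at C7 or C7' can epimerize at C8 or C8'. The C7 hydroxyl is benzylic and para to a methoxy group: it ionizes readily in acid (the cation can be trapped by ring A) and is cleaved by hydrogenolysis, so it must arrive late and be unmasked without acid or hydrogen. Both phenols must be protected through the organometallic steps. The hard part is the absolute configuration of the cis C8/C8' pair, because the ring offers no directing group beyond its ether oxygen. The strategy rests on a hidden symmetry: apart from the oxidation level at C7 and C7', the arms on C8 and C8' are identical, so the core is the meso diol 3 with two enantiotopic CH2OH groups.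

## Retrosynthetic reasoning

**16 to 15 (O–Si bonds).** The last operation is removal of the two phenol silyl groups. Triisopropylsilyl ethers are chosen because they survive aryllithium and arylmagnesium formation, mild acid and hydrogenation, and leave under buffered fluoride, which spares the acid-labile C7 carbinol.

**15 to 13 and 14 (C7–ring B bond).** Cutting between C7 and ring B gives aldehyde 13 and the arylmagnesium bromide 14. This cut creates C7 as the last stereocenter, next to C8, so 1,2-induction can be used. It also introduces the fragile benzylic alcohol only one step before the end. A cut at C7–C8 would need an enolate-type carbon at C8 and would put the cis ring junction at risk. The forward reaction must add the aryl group to the aldehyde face anti to C8' without enolizing C8.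

**13 to 12 (oxidation level at C7).** The aldehyde comes from the primary alcohol 12 by a non-basic oxidation. Nothing is cut; the aldehyde is made only when needed because it is the most epimerizable compound of the route.

**12 to 11 (C7'=O removed).** The C7' methylene is traced back to the aryl ketone 11. A carbonyl at C7' is what allows ring A to be attached by acyl chemistry, and a para-methoxy aryl ketone is reducible to CH2 by hydrogenolysis. The forward step must deoxygenate C7' fully while leaving C8' and the silyl ether untouched.

**11 to 6 and 9 (C7'–ring A bond).** Cutting between C7' and ring A gives the bicyclic lactone 6 and the aryllithium 9. The lactone delivers exactly one acyl equivalent at C7' and at the same time releases C7 as a free CH2OH, so the two arms emerge differentiated without protecting groups. The forward step must stop at mono-addition.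

**6 to 3 (the temporary O–C7' bond and the C7' oxidation level).** Lactone 6 is the meso diol 3 with one arm raised to the acid level and tied to the other arm. Reversing this is an enantiotopic-group-selective dehydrogenation. It is the only place where absolute configuration is introduced, and it needs no stoichiometric chiral material. No carbon–carbon bond is formed; the gain is two defined ring stereocenters and two chemically distinct arms in one catalytic step.

**3 to 2 to 1 (functional group changes).** Diol 3 follows from the cis diester 2 by hydride reduction, and 2 from the aromatic diester 1 by catalytic hydrogenation, where syn delivery of hydrogen gives the cis geometry. The tetrahydrofuran ring and both arms are thus bought in one commercial compound.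

**14 and 9 to 8 to 7.** Both aryl nucleophiles come from the same bromide 8, the silyl ether of commercial phenol 7, since rings A and B are identical.

## Alternatives that were turned down

**Alternative 1: photochemical oxetane formation on a 3-benzylfuran.**
- Disconnection: C7–C8, with a temporary O–C9 bond.
- Forward key step: excited 4-methoxy-3-(triisopropylsilyloxy)benzaldehyde A1 adds across the unsubstituted C8=C9 bond of 3-{[4-methoxy-3-(triisopropylsilyloxy)phenyl]methyl}furan A2 (Paternò–Büchi reaction) to give the exo-aryl oxetane A3.
- Completion: hydrogenation of the remaining enol ether from the convex face would set C8' cis, and reductive opening of the acetal C9–O bond would lead to 15.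
- In its favour: it forms a skeletal carbon–carbon bond and fixes C7 relative to C8 in one step, through the usual exo preference of furan–aryl aldehyde cycloadditions. It is shorter than the chosen route, and stronger on the C7 problem, which the chosen route leaves to a Felkin–Anh addition.
- Against it: A2 has two different furan double bonds, and an alkyl group at C8' gives little reason for the excited aldehyde to prefer the unsubstituted one. Both partners are achiral, so A3 forms as a racemate and a resolution would be needed. The oxetane C7–O bond in A3 is a para-alkoxybenzylic ether, so Lewis-acidic opening of the acetal risks ionization at C7 instead.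
- Comparison: the chosen strategy gives up the carbon–carbon bond formation but has no regiochemical question and a catalytic source of absolute configuration.

**Alternative 2: rhodium-catalysed arylative enyne cyclization.**
- Disconnection: C7–ring B and C8–C8'.
- Forward key step: with [Rh(OH)(BINAP)]2, the aryl group of [4-methoxy-3-(triisopropylsilyloxy)phenyl]boronic acid A5 is transferred to the terminal alkyne carbon of the (E)-cinnamyl propargyl ether A4. The alkenylrhodium then closes onto the styrene, and protonation of the benzylic rhodium gives the (R,E)-benzylidene tetrahydrofuran A6.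
- Completion: hydroboration–oxidation anti to the C8' substituent would give 15, the alkene geometry translating into the C7 configuration by syn addition.
- In its favour: this is the most step-economical plan. It builds the ring, two carbon–carbon bonds and the first stereocenter catalytically, and it sets C7 stereospecifically. On all these points it is stronger than the chosen route.
- Against it: the ring-closing carbometalation must occur on an unactivated 1,2-disubstituted styrene, whereas alkenylrhodium intermediates of this kind normally need an electron-poor acceptor. The benzylic rhodium must be protonated faster than it undergoes β-hydride elimination. Terminal alkynes tend to divert such catalysts through alkynyl species. The hydroboration face is controlled by a single benzyl group next to a nearly flat exocyclic alkene.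
- Comparison: the chosen strategy is longer, but every step has a direct counterpart on its substrate class, and the stereochemical risk sits in one known desymmetrization.

**Alternative 3: carbonyl ylide cycloaddition to a γ-aryl butenolide.**
- Disconnection: C8–C9 and C8'–C9'.
- Forward key step: the parent carbonyl ylide, released by CsF from chloromethyl (trimethylsilyl)methyl ether A8, adds suprafacially to the C8=C8' bond of (S)-5-[4-methoxy-3-(triisopropylsilyloxy)phenyl]furan-2(5H)-one A7, anti to the aryl group, giving the cis-fused bicyclic lactone A9.
- Completion: hydrogenolysis of the benzylic lactone C7'–O bond in A9 removes the controlling stereocenter, and adjustment of C7 to the aldehyde level would join the route at 13.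
- In its favour: it constructs the tetrahydrofuran ring itself with both ring stereocenters by substrate control. The cis relationship is guaranteed by the ring alkene. The chosen route builds no skeleton at this stage.
- Against it: A7 must be made enantiopure first. Its γ-hydrogen is both benzylic and vinylogous to the carbonyl, so the basic fluoride medium can racemize it or move the double bond through the furanolate. The unstabilized ylide is a short-lived dipole facing a β-substituted acceptor. Further steps are needed to bring C7 from acid to aldehyde, and the C7 problem remains the same as in the chosen route.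
- Comparison: the chosen strategy reaches an equivalent differentiated intermediate (6) in three steps from a commercial diester, without a configurationally fragile precursor.

Key step: step 3

Assumption: the sense in which Cp*Ir[TsNCH(Ph)CH(Ph)NH] distinguishes the two CH2OH groups of 3 cannot be derived from first principles. The two enantiomers of the ligand are equally available; the one that delivers the drawn lactone is used.

## Route

Step 1
Reactants: 1 diethyl furan-3,4-dicarboxylate
Product: 2 diethyl (3R,4S)-tetrahydrofuran-3,4-dicarboxylate (cis, meso)
Conditions: H2 (50 bar), 5% Rh/Al2O3, EtOH, 60 °C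
Reagents that add atoms: none
Why: Heterogeneous hydrogenation of a heteroarene delivers hydrogen from the catalyst surface to one face, so the two ester groups end up cis; Rh/Al2O3 saturates furans with little ring C–O hydrogenolysis.

Step 2
Reactants: 2 diethyl (3R,4S)-tetrahydrofuran-3,4-dicarboxylate
Product: 3 [(3R,4S)-tetrahydrofuran-3,4-diyl]dimethanol (cis, meso)
Conditions: LiAlH4, THF, 0 °C to rt; aqueous NaOH work-up
Reagents that add atoms: none
Why: Hydride reduction of both esters to primary alcohols; the intermediate aldehydes are reduced faster than they can enolize, so the cis (meso) relationship is retained.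

Step 3
Reactants: 3 [(3R,4S)-tetrahydrofuran-3,4-diyl]dimethanol
Product: 6 (3aS,6aR)-tetrahydro-1H,3H-furo[3,4-c]furan-1-one, via hydroxy aldehyde 4 (not isolated), via lactol 5 (not isolated)
Conditions: Cp*Ir[trans-TsNCH(Ph)CH(Ph)NH] (2 mol%, enantiomer chosen for the required configuration of 6), acetone, 30 °C
Reagents that add atoms: none
Why: This is an Oppenauer-type transfer dehydrogenation with acetone as hydrogen acceptor, the closest known reaction type being the enantioselective oxidative lactonization of meso 1,4-diols by chiral Cp*Ir and Ru amido complexes. The 16-electron trivalent iridium amide takes the carbinol hydrogen as hydride on the metal and the hydroxyl proton on nitrogen through a six-membered outer-sphere transition state, and acetone regenerates the amide. The hydroxy aldehyde 4 is captured at once by the neighbouring cis CH2OH in a 5-exo-trig hemiacetalization, which closes the second five-membered ring as the cis-fused lactol 5 and removes the epimerizable aldehyde. A second dehydrogenation at the lactol C–H gives lactone 6 irreversibly, so the temporary O–C7' bond and the C7' carbonyl are in place. C8 and C8' already exist in 3 with their cis relationship; the step makes them the two defined stereocenters of a chiral molecule (3aS and 6aR), and both are controlled by one element, the catalyst's choice of which CH2OH is oxidized. The chiral N-sulfonyl diamine ligand makes that choice through the fit of the ring behind the reacting carbinol against its tosyl and phenyl groups, there being no substrate bias. The selectivity needed is therefore enantiotopic-group selectivity only; chemoselectivity is secured by the substrate, since only the primary carbinol and lactol C–H bonds can be dehydrogenated and cis arms on a five-membered ring close without strain.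

Step 4
Reactants: 7 5-bromo-2-methoxyphenol
Product: 8 (5-bromo-2-methoxyphenoxy)tri(propan-2-yl)silane
Conditions: TIPSCl, imidazole, DMF, rt
Reagents that add atoms: triisopropylsilyl chloride (TIPSCl), CC(C)[Si](Cl)(C(C)C)C(C)C
Why: Imidazole-promoted silylation of a phenol; the bulky aryl silyl ether tolerates the organometallic steps, mild acid and hydrogenation, and the bromine sits meta to the silyloxy group, so no silyl migration to carbon can follow lithiation.

Step 5
Reactants: 8 (5-bromo-2-methoxyphenoxy)tri(propan-2-yl)silane; 6 (3aS,6aR)-tetrahydro-1H,3H-furo[3,4-c]furan-1-one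
Product: 11 [(3R,4R)-4-(hydroxymethyl)tetrahydrofuran-3-yl][4-methoxy-3-(triisopropylsilyloxy)phenyl]methanone, via aryllithium 9 (not isolated), via bicyclic hemiketal 10 (not isolated)
Conditions: 8, n-BuLi, THF, −78 °C; add to 6, THF, −78 °C; AcOH, −78 °C, then warm
Reagents that add atoms: none
Why: Bromine–lithium exchange followed by nucleophilic acyl substitution on the γ-lactone; the tetrahedral adduct (the lithium alkoxide of hemiketal 10) persists at −78 °C, which holds the reaction at mono-addition. The cold acidic quench avoids base-mediated epimerization at C8' once the ketone is released, and the cis isomer is the only one that can rest as the hemiketal.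

Step 6
Reactants: 11 [(3R,4R)-4-(hydroxymethyl)tetrahydrofuran-3-yl][4-methoxy-3-(triisopropylsilyloxy)phenyl]methanone
Product: 12 [(3R,4R)-4-{[4-methoxy-3-(triisopropylsilyloxy)phenyl]methyl}tetrahydrofuran-3-yl]methanol
Conditions: H2 (4 bar), 10% Pd/C, AcOH, HClO4 (cat.), rt
Reagents that add atoms: none
Why: Acid-assisted catalytic hydrogenolysis of an aryl ketone activated by a para methoxy group, through the benzylic alcohol (or through the cyclic benzylic ether formed from the hemiketal, which is cleaved in the same way), takes C7' to CH2 and leaves C7 as a free primary alcohol. The aryl silyl ether, the arene and the tetrahydrofuran ring are not reduced under these conditions.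

Step 7
Reactants: 12 [(3R,4R)-4-{[4-methoxy-3-(triisopropylsilyloxy)phenyl]methyl}tetrahydrofuran-3-yl]methanol
Product: 13 (3S,4R)-4-{[4-methoxy-3-(triisopropylsilyloxy)phenyl]methyl}tetrahydrofuran-3-carbaldehyde
Conditions: Dess–Martin periodinane, pyridine, CH2Cl2, 0 °C; used crude
Reagents that add atoms: none
Why: Dess–Martin oxidation of a primary alcohol to the aldehyde under buffered, essentially neutral conditions; the aldehyde is taken on cold and without chromatography because C8 can epimerize toward the trans isomer.

Step 8
Reactants: 13 (3S,4R)-4-{[4-methoxy-3-(triisopropylsilyloxy)phenyl]methyl}tetrahydrofuran-3-carbaldehyde; 8 (5-bromo-2-methoxyphenoxy)tri(propan-2-yl)silane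
Product: 15 (S)-[4-methoxy-3-(triisopropylsilyloxy)phenyl][(3S,4R)-4-{[4-methoxy-3-(triisopropylsilyloxy)phenyl]methyl}tetrahydrofuran-3-yl]methanol, via arylmagnesium bromide 14 (not isolated)
Conditions: 8, Mg (activated with 1,2-dibromoethane), THF, 40 °C; then 13, THF, −78 °C; pH 7 buffer
Reagents that add atoms: none
Why: Grignard 1,2-addition to an α-branched aldehyde under Felkin–Anh control: with the C8–C8' bond perpendicular to the carbonyl plane and the carbonyl oxygen on the C9 side, the aryl group enters past the C8 hydrogen, anti to C8', which gives 7S. A six-membered magnesium chelate between the carbonyl oxygen and the ring oxygen would expose the same face, and the low temperature limits enolization at C8.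

Step 9
Reactants: 15 (S)-[4-methoxy-3-(triisopropylsilyloxy)phenyl][(3S,4R)-4-{[4-methoxy-3-(triisopropylsilyloxy)phenyl]methyl}tetrahydrofuran-3-yl]methanol
Product: 16 5-{[(3R,4S)-4-[(S)-hydroxy(3-hydroxy-4-methoxyphenyl)methyl]tetrahydrofuran-3-yl]methyl}-2-methoxyphenol
Conditions: Bu4NF, AcOH, THF, 0 °C to rt
Reagents that add atoms: none
Why: Fluoride-induced cleavage of both aryl silyl ethers; buffering with acetic acid keeps the phenols protonated, and the acid-labile, hydrogenolysis-prone C7 carbinol sees neither strong acid nor hydrogen, so no stereocenter is touched.

## Compound list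

1 | diethyl furan-3,4-dicarboxylate | CCOC(=O)c1cocc1C(=O)OCC | starting material
2 | diethyl (3R,4S)-tetrahydrofuran-3,4-dicarboxylate (cis, meso) | CCOC(=O)[C@H]1COC[C@H]1C(=O)OCC | intermediate
3 | [(3R,4S)-tetrahydrofuran-3,4-diyl]dimethanol (cis, meso) | OC[C@H]1COC[C@H]1CO | intermediate
4 | (3R,4R)-4-(hydroxymethyl)tetrahydrofuran-3-carbaldehyde | O=C[C@H]1COC[C@H]1CO | intermediate
5 | (3aS,6aR)-tetrahydro-1H,3H-furo[3,4-c]furan-1-ol (both C1 epimers) | OC1[C@H]2COC[C@H]2CO1 | intermediate
6 | (3aS,6aR)-tetrahydro-1H,3H-furo[3,4-c]furan-1-one | O=C1[C@H]2COC[C@H]2CO1 | intermediate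
7 | 5-bromo-2-methoxyphenol | COc1ccc(Br)cc1O | starting material
8 | (5-bromo-2-methoxyphenoxy)tri(propan-2-yl)silane | COc1ccc(Br)cc1O[Si](C(C)C)(C(C)C)C(C)C | intermediate
9 | [4-methoxy-3-(triisopropylsilyloxy)phenyl]lithium | [Li]c1ccc(OC)c(O[Si](C(C)C)(C(C)C)C(C)C)c1 | intermediate
10 | (3aS,6aR)-1-[4-methoxy-3-(triisopropylsilyloxy)phenyl]tetrahydro-1H,3H-furo[3,4-c]furan-1-ol (formed as its lithium alkoxide; both C1 epimers) | OC1(c2ccc(OC)c(O[Si](C(C)C)(C(C)C)C(C)C)c2)[C@H]2COC[C@H]2CO1 | intermediate
11 | [(3R,4R)-4-(hydroxymethyl)tetrahydrofuran-3-yl][4-methoxy-3-(triisopropylsilyloxy)phenyl]methanone | O=C(c1ccc(OC)c(O[Si](C(C)C)(C(C)C)C(C)C)c1)[C@H]1COC[C@H]1CO | intermediate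
12 | [(3R,4R)-4-{[4-methoxy-3-(triisopropylsilyloxy)phenyl]methyl}tetrahydrofuran-3-yl]methanol | COc1ccc(C[C@H]2COC[C@H]2CO)cc1O[Si](C(C)C)(C(C)C)C(C)C | intermediate
13 | (3S,4R)-4-{[4-methoxy-3-(triisopropylsilyloxy)phenyl]methyl}tetrahydrofuran-3-carbaldehyde | COc1ccc(C[C@H]2COC[C@H]2C=O)cc1O[Si](C(C)C)(C(C)C)C(C)C | intermediate
14 | bromo[4-methoxy-3-(triisopropylsilyloxy)phenyl]magnesium | Br[Mg]c1ccc(OC)c(O[Si](C(C)C)(C(C)C)C(C)C)c1 | intermediate
15 | (S)-[4-methoxy-3-(triisopropylsilyloxy)phenyl][(3S,4R)-4-{[4-methoxy-3-(triisopropylsilyloxy)phenyl]methyl}tetrahydrofuran-3-yl]methanol | COc1ccc(C[C@H]2COC[C@H]2[C@H](O)c2ccc(OC)c(O[Si](C(C)C)(C(C)C)C(C)C)c2)cc1O[Si](C(C)C)(C(C)C)C(C)C | intermediate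
16 | 5-{[(3R,4S)-4-[(S)-hydroxy(3-hydroxy-4-methoxyphenyl)methyl]tetrahydrofuran-3-yl]methyl}-2-methoxyphenol | COc1ccc(C[C@H]2COC[C@H]2[C@H](O)c2ccc(OC)c(O)c2)cc1O | target

## Step count and risk

Total step count: 9. Longest linear sequence: 8 steps (1 to 16 through steps 1, 2, 3, 5, 6, 7, 8 and 9); step 4 is the side branch that supplies both aryl groups.

**Step 3 (key step).** The most likely failure is insufficient discrimination between the two enantiotopic CH2OH groups, which differ only through the ring behind them. Slow turnover is also possible if the ring oxygen or the product lactone occupies the vacant site of the iridium amide. Fallback, from 3 back to 6, desymmetrizes by enzymatic acylation instead of oxidation. A lipase, selected for the arm shown, with vinyl acetate would give the monoacetate [(3S,4S)-4-(hydroxymethyl)tetrahydrofuran-3-yl]methyl acetate F1. Oxidation of its free CH2OH with TEMPO and PhI(OAc)2 in aqueous MeCN would give (3R,4S)-4-[(acetyloxy)methyl]tetrahydrofuran-3-carboxylic acid F2. K2CO3 in MeOH followed by acidification would remove the acetate and close the hydroxy acid to lactone 6.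

**Step 8.** Poor facial selectivity at C7 is the main risk, since the two α-substituents of C8 differ only moderately in size. Enolization of the aldehyde by the basic reagent, with drift of C8 to the trans series, is the second. Fallback, from the crude carbinol of step 8 back to 15, sets C7 by reagent control. Dess–Martin oxidation would give the ketone [4-methoxy-3-(triisopropylsilyloxy)phenyl][(3S,4R)-4-{[4-methoxy-3-(triisopropylsilyloxy)phenyl]methyl}tetrahydrofuran-3-yl]methanone F3. Corey–Bakshi–Shibata reduction with the 2-methyl oxazaborolidine of the required handedness and BH3·SMe2 (aryl as the large group) would return the 7S alcohol 15. The reagent must override the ketone's own bias here, because hydride addition in the Felkin–Anh sense leads to the other C7 configuration.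

**Step 5.** A second aryl addition can occur if the tetrahedral adduct collapses before the quench, and the lactone can be deprotonated by the aryllithium instead of attacked. Fallback, from 6 back to 11, uses an amide that cannot over-add. MeNH(OMe)·HCl with AlMe3 would open the lactone to (3R,4R)-4-(hydroxymethyl)-N-methoxy-N-methyltetrahydrofuran-3-carboxamide F4. Et3SiCl and imidazole would give (3R,4S)-N-methoxy-N-methyl-4-{[(triethylsilyl)oxy]methyl}tetrahydrofuran-3-carboxamide F5. Aryllithium 9 would then give [4-methoxy-3-(triisopropylsilyloxy)phenyl][(3R,4S)-4-{[(triethylsilyl)oxy]methyl}tetrahydrofuran-3-yl]methanone F6 through the stable chelated adduct. AcOH in aqueous THF would remove the alkyl silyl ether selectively to give 11.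

**Step 6.** The deoxygenation can stall at the benzylic alcohol or cyclic ether stage. The acid can also cause enolization of the ketone (epimerization at C8') or loss of the aryl silyl group. Fallback, from 11 back to 12, separates the two reductions. Et3SiH with BF3·OEt2 in CH2Cl2 at −78 °C would reduce the hemiketal form through its oxocarbenium ion to triisopropyl{2-methoxy-5-[(3aS,6aR)-tetrahydro-1H,3H-furo[3,4-c]furan-1-yl]phenoxy}silane F7, with no enolizable ketone left. Neutral hydrogenolysis of its para-alkoxybenzylic C–O bond (H2, Pd(OH)2/C, EtOAc) would then open the ring to 12.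

**Step 1.** The furan carries two acceptor groups and may be saturated slowly or only partly, and forcing conditions invite C–O hydrogenolysis. Fallback, from 1 back to 3, reverses the order of the two reductions. LiAlH4 would reduce 1 to furan-3,4-diyldimethanol F8, an electron-rich furan that should take up hydrogen readily over Rh/Al2O3 in EtOH with syn delivery, giving the cis diol 3 directly.

## Further compounds

F1 | step 3 | [(3S,4S)-4-(hydroxymethyl)tetrahydrofuran-3-yl]methyl acetate | OC[C@H]1COC[C@H]1COC(C)=O
F2 | step 3 | (3R,4S)-4-[(acetyloxy)methyl]tetrahydrofuran-3-carboxylic acid | OC(=O)[C@H]1COC[C@H]1COC(C)=O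
F3 | step 8 | [4-methoxy-3-(triisopropylsilyloxy)phenyl][(3S,4R)-4-{[4-methoxy-3-(triisopropylsilyloxy)phenyl]methyl}tetrahydrofuran-3-yl]methanone | COc1ccc(C[C@H]2COC[C@H]2C(=O)c2ccc(OC)c(O[Si](C(C)C)(C(C)C)C(C)C)c2)cc1O[Si](C(C)C)(C(C)C)C(C)C
F4 | step 5 | (3R,4R)-4-(hydroxymethyl)-N-methoxy-N-methyltetrahydrofuran-3-carboxamide | CON(C)C(=O)[C@H]1COC[C@H]1CO
F5 | step 5 | (3R,4S)-N-methoxy-N-methyl-4-{[(triethylsilyl)oxy]methyl}tetrahydrofuran-3-carboxamide | CON(C)C(=O)[C@H]1COC[C@H]1CO[Si](CC)(CC)CC
F6 | step 5 | [4-methoxy-3-(triisopropylsilyloxy)phenyl][(3R,4S)-4-{[(triethylsilyl)oxy]methyl}tetrahydrofuran-3-yl]methanone | O=C(c1ccc(OC)c(O[Si](C(C)C)(C(C)C)C(C)C)c1)[C@H]1COC[C@H]1CO[Si](CC)(CC)CC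
F7 | step 6 | triisopropyl{2-methoxy-5-[(3aS,6aR)-tetrahydro-1H,3H-furo[3,4-c]furan-1-yl]phenoxy}silane (both C1 epimers) | COc1ccc(C2[C@H]3COC[C@H]3CO2)cc1O[Si](C(C)C)(C(C)C)C(C)C
F8 | step 1 | furan-3,4-diyldimethanol | OCc1cocc1CO
A1 | alternative 1 | 4-methoxy-3-(triisopropylsilyloxy)benzaldehyde | COc1ccc(C=O)cc1O[Si](C(C)C)(C(C)C)C(C)C
A2 | alternative 1 | 3-{[4-methoxy-3-(triisopropylsilyloxy)phenyl]methyl}furan | COc1ccc(Cc2ccoc2)cc1O[Si](C(C)C)(C(C)C)C(C)C
A3 | alternative 1 | exo-6-aryl-4-(arylmethyl)-2,7-dioxabicyclo[3.2.0]hept-3-ene, aryl = 4-methoxy-3-(triisopropylsilyloxy)phenyl | COc1ccc(CC2=CO[C@@H]3[C@H]2[C@H](O3)c2ccc(OC)c(O[Si](C(C)C)(C(C)C)C(C)C)c2)cc1O[Si](C(C)C)(C(C)C)C(C)C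
A4 | alternative 2 | triisopropyl{2-methoxy-5-[(E)-3-(prop-2-yn-1-yloxy)prop-1-en-1-yl]phenoxy}silane | COc1ccc(/C=C/COCC#C)cc1O[Si](C(C)C)(C(C)C)C(C)C
A5 | alternative 2 | [4-methoxy-3-(triisopropylsilyloxy)phenyl]boronic acid | COc1ccc(B(O)O)cc1O[Si](C(C)C)(C(C)C)C(C)C
A6 | alternative 2 | (R,E)-3-(arylmethyl)-4-(arylmethylidene)tetrahydrofuran, aryl = 4-methoxy-3-(triisopropylsilyloxy)phenyl | COc1ccc(C[C@H]2COC/C2=C/c2ccc(OC)c(O[Si](C(C)C)(C(C)C)C(C)C)c2)cc1O[Si](C(C)C)(C(C)C)C(C)C
A7 | alternative 3 | (S)-5-[4-methoxy-3-(triisopropylsilyloxy)phenyl]furan-2(5H)-one | COc1ccc([C@@H]2C=CC(=O)O2)cc1O[Si](C(C)C)(C(C)C)C(C)C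
A8 | alternative 3 | chloromethyl (trimethylsilyl)methyl ether | C[Si](C)(C)COCCl
A9 | alternative 3 | cis-fused exo-3-[4-methoxy-3-(triisopropylsilyloxy)phenyl]tetrahydro-1H,3H-furo[3,4-c]furan-1-one | COc1ccc([C@@H]3[C@H]2COC[C@H]2C(=O)O3)cc1O[Si](C(C)C)(C(C)C)C(C)C
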